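**The impossibility.** I cannot follow a falling [reagent] through a feed by hand, so I replace the curve by its mean, and I replace the spread of ages of the dosed starting material by its mean age, the time since the middle of what has been dosed.

| flask | starting material | reagent | remark | time |
|---|---|---|---|---|
| north-east | 0.17 M (fed, over 2.5 min) | 0.45 M | run made earlier; the fed solution adds 0.10 times the starting volume |  |
| south-east | 0.35 M (fed, over 2.5 min) | 0.45 M | run made earlier; the fed solution adds 0.10 times the starting volume |  |
| north | 0.50 M (fed, over 2.5 min) | 0.39 M | run made earlier; the fed solution adds 0.10 times the starting volume |  |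
| Friday's | 0.50 M (fed, over 4.0 min) | 0.120 M | the fed solution adds 0.10 times the starting volume | 2.5 min |
| Sunday's | 0.50 M (fed, over 0.80 min) | 0.450 M | the fed solution adds 0.10 times the starting volume | 2.5 min |
| Tuesday's | 0.30 M (fed, over 1.5 min) | 0.300 M | the fed solution adds 0.10 times the starting volume | 2.5 min |
| Monday's | 0.50 M (fed, over 2.5 min) | 0.450 M | the fed solution adds 0.10 times the starting volume | 2.5 min |
| Thursday's | 0.50 M (fed, over 0.80 min) | 2.00 M | the fed solution adds 0.10 times the starting volume | 2.5 min |

- north-east (time / s: mono adduct / %, starting material / %): 10.0: 0.2, 6.6; 25.0: 1.2, 15.3; 50.0: 4.6, 27.1; 80.0: 10.2, 39.9; 120: 18.0, 54.4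
- south-east (time / s: mono adduct / %, starting material / %): 10.0: 0.3, 6.9; 25.0: 1.1, 15.0; 50.0: 5.5, 27.8; 80.0: 10.5, 40.8; 120: 17.6, 55.2
- north (time / s: mono adduct / %, starting material / %): 20.0: 1.3, 13.2; 40.0: 3.1, 22.9; 60.0: 5.6, 33.3; 80.0: 8.9, 41.8; 120: 15.9, 57.9

(standard deviation of a reading: 0.3 percentage points)

- charges are per starting volume, the dose included; the dosed solution carries all of it
- the analysis behind the earlier runs scatters by 0.3 percentage points, standard deviation
- percentages count the whole charge, also what has not yet gone in

1. the flasks put in order of amount of mono adduct, in percent of the starting material charged, best first, at 2.5 min (Friday's / Sunday's / Tuesday's / Monday's / Thursday's)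
2. the amount of mono adduct, in percent of the starting material charged of the flask you put first, at 2.5 min
3. the amount of mono adduct, in percent of the starting material charged of the flask you put last, at 2.5 min

**The ledger.** The north run has 0.39 M of reagent against 0.50 M of starting material, so reagent is the limiting reagent there, and I close its books at 120 s. By then 80.0 % of the charge has gone in, 57.9 % stands as starting material, 15.9 % stands as mono adduct, and a gap of 6.2 percentage points has gone further. I book the mono adduct at one reagent and the gap at two, as a second addition, so 0.142 M is spent and 0.248 M remains. The mean of start and end, over the volume at that moment, is 0.296 M.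

**The exposure.** I call exposure the product of a constant, mean [reagent] and mean age, so that starting material left is the dosed share times e to the minus exposure. The north run reads an exposure of 0.323, which gives the exposure constant 0.0182 M⁻¹ s⁻¹, a reading that carries the scatter of the run. With equal steps, mono adduct over starting material would equal the exposure, and the reagent bill per mole dosed would nearly equal it too while it stays under one. The north ratio is 0.849 of that, so I take mono adduct as this factor times dosed share times exposure times e to the minus exposure, a curve that peaks at exposure one.

**My reckoning.** Letting [reagent] fall by the bill, I get for Sunday's an exposure per unit of [reagent] of 2.09 M⁻¹, hence an exposure of 0.617 and mono adduct of 28.3 %. Monday's gets 1.24 M⁻¹ per unit, hence 0.427 and 23.7 %. Tuesday's gets 1.74 M⁻¹ per unit, hence 0.414 and 23.2 %, and by this reckoning I cannot part Monday's from Tuesday's. Friday's, 62.5 % dosed, gets 1.29 M⁻¹ per unit, hence 0.129 and 6.00 %. In Thursday's I take the bill at its limit of two per mole, so I use a mean of 1.50 M before dilution, which gives an exposure of 3.13, past the peak, and mono adduct of 11.6 %.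

**The forecast.** The forecast says Sunday's > Tuesday's > Thursday's > Monday's > Friday's, with 31 % first and 10.5 % last, on “an order in reagent nearer 0.5 than 1”. It gives Thursday's 25 percent, so we part there, since I hold Thursday's below Monday's.

**The result.** The flasks come out as Sunday's > Tuesday's > Monday's > Thursday's > Friday's, with 28.0 % first and 6.03 % last, under these steps:

    reagent + mono adduct → double product (k = 0.0180 M⁻¹ s⁻¹)
    mono adduct ⇌ isomer of the product (K = 1.40, k = 0.00220 s⁻¹)
    starting material + reagent → mono adduct (k = 0.0180 M⁻¹ s⁻¹)

Thursday's holds 13.9 % of mono adduct and 74.4 % of double product at 2.50 min, and the exposure I reckoned for Thursday's, 3.13, stands past one. For the flask like Sunday's with 1.8 M of reagent, the same constant, with the mean of [reagent] taken as for Thursday's, gives an exposure of 2.71, so 6.65 % of starting material left, and that flask holds 7.75 % of starting material.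

The runs were generated by integration with made-up constants; scatter was added.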